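The fifteen carbons of the decalin core (rings A and B with C11–C15) are one head-to-tail farnesyl chain, so the synthesis rests on disconnecting C6–C7, C5–C10 and the C4–O bond together. A class 1 sesquiterpene cyclase folds (2E,6E)-farnesyl diphosphate, closes both rings and sets C4, C5, C7 and C10 in one operation, placing the hydroxyl on the axial 4β position, syn to the C10 methyl, where uncatalysed cation capture does not go. The precursor is the acyclic allylic diphosphate, made from farnesol in two steps. Hydrogenation of the isopropenyl group, enzymatic hydroxylation of the axial 6β-H and acylation of O6 with silyl-protected 3-hydroxycinnamoyl chloride finish the route.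

Key step: step 3

Assumption: atoms carry eudesmane numbers (ring A = C1–C5 and C10, ring B = C5–C10, C14 on C10, C15 on C4), β is the face of C14, and diphosphate 3 is drawn as the free acid but handled as its ammonium salt.

Step 1
Reactants: 1 (2E,6E)-farnesol
Product: 2 (2E,6E)-farnesyl chloride
Conditions: NCS, Me2S, CH2Cl2, −40 → 0 °C
Reagents that add atoms: N-chlorosuccinimide, O=C1CCC(=O)N1Cl
Why: Corey–Kim chlorination, in which the alkoxysulfonium ion formed from 1 is displaced by chloride at the primary carbon in an SN2 step, so the allylic system is not transposed and both E alkenes are kept.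

Step 2
Reactants: 2 (2E,6E)-farnesyl chloride
Product: 3 (2E,6E)-farnesyl diphosphate (isolated as its ammonium salt)
Conditions: (n-Bu4N)3HP2O7, MeCN, rt; then cation exchange (NH4+ form), aq NH4HCO3, lyophilise
Reagents that add atoms: tris(tetrabutylammonium) hydrogen diphosphate, CCCC[N+](CCCC)(CCCC)CCCC.CCCC[N+](CCCC)(CCCC)CCCC.CCCC[N+](CCCC)(CCCC)CCCC.OP(=O)([O-])OP(=O)([O-])[O-]
Why: SN2 displacement of the primary allylic chloride by the diphosphate anion in acetonitrile (allylic diphosphorylation), the standard preparation of prenyl diphosphates, which leaves the alkene geometry untouched.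

Step 3
Reactants: 3 (2E,6E)-farnesyl diphosphate
Product: 5 (4S,5R,7R,10R)-eudesm-11-en-4-ol (4β-OH; 5α-H; 7β-isopropenyl; 10β-methyl), via (R)-germacrene A 4 (not isolated)
Conditions: recombinant class 1 sesquiterpene synthase chosen by screening (and active-site mutagenesis if needed) for 4β hydration, MgCl2, HEPES buffer pH 7.5, 30 °C, pentane overlay
Reagents that add atoms: water, O
Why: Class 1 terpene-synthase cationic cyclisation: divalent magnesium bound to the diphosphate triggers ionisation, the C7=C11 alkene attacks C6 to close the ten-membered ring (Markovnikov, with the C11 cation left outside the ring), and loss of a C12 proton gives enzyme-bound 4. Reprotonation at C1 generates the C10 cation, which is attacked across the ring by C5 of the C4=C5 alkene (6-endo with respect to ring A, 6-exo with respect to ring B), and the resulting C4 cation is quenched by an active-site water molecule. The closest known reaction type is the conversion of farnesyl diphosphate into eudesmane tertiary alcohols by hydroxylating sesquiterpene synthases that pass through a germacrene intermediate. C7 (R) is set by the alkene face that the enzyme-bound chain presents to C6, while C5 and C10 follow from the chair–chair fold of the E,E-diene, in which anti addition across both E alkenes gives the trans ring fusion (5α-H, 10β-methyl) and leaves the C7 side chain equatorial. C4 (S, axial 4β-OH) is set by the position of the bound water on the β face, an outcome that the uncatalysed anti addition (equatorial 4α capture) does not give. The step therefore needs enzyme control over the fold, the face of hydration and water capture over proton loss, whereas the substrate contributes only the E geometry of its two trisubstituted alkenes, which fixes the relative configuration at C5 and C10.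

Step 4
Reactants: 5 (4S,5R,7R,10R)-eudesm-11-en-4-ol
Product: 6 (4S,5R,7R,10R)-eudesman-4-ol (eudesman-4β-ol)
Conditions: H2 (1 atm), RhCl(PPh3)3 (cat.), toluene–EtOH, rt
Reagents that add atoms: none
Why: Homogeneous hydrogenation with Wilkinson's catalyst reduces the unhindered 1,1-disubstituted alkene without double-bond migration, so C7 is not touched, C11 is not a stereocentre and the tertiary alcohol is inert.

Step 5
Reactants: 6 (4S,5R,7R,10R)-eudesman-4-ol
Product: 7 (4S,5S,6R,7S,10R)-eudesmane-4,6-diol (4β,6β-diol)
Conditions: cytochrome P450 BM3 (CYP102A1) variant picked from a mutant panel for C6β selectivity, NADP+ (cat.), D-glucose, glucose dehydrogenase, air, KPi buffer pH 8.0, 2% DMSO, 25 °C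
Reagents that add atoms: dioxygen, O=O
Why: Cytochrome P450 C–H hydroxylation by hydrogen abstraction and oxygen rebound, a reaction type established for methylene groups of sesquiterpenoids with engineered variants, proceeds with retention, so removal of the axial 6β-H gives the axial 6β-OH (6R), the site being fixed by the variant chosen in the screen and the saturated substrate offering no alkene for epoxidation.

Step 6
Reactants: 8 (E)-3-hydroxycinnamic acid
Product: 9 tert-butyldimethylsilyl (E)-3-[3-(tert-butyldimethylsilyloxy)phenyl]prop-2-enoate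
Conditions: TBSCl (2.3 equiv), imidazole, DMF, rt
Reagents that add atoms: tert-butyldimethylsilyl chloride, CC(C)(C)[Si](C)(C)Cl
Why: Imidazole-promoted silylation converts the phenol and the carboxylic acid into their TBS derivatives in one operation, which masks the phenol for the later acylation and prepares the acid for direct activation.

Step 7
Reactants: 9 tert-butyldimethylsilyl (E)-3-[3-(tert-butyldimethylsilyloxy)phenyl]prop-2-enoate
Product: 10 (E)-3-[3-(tert-butyldimethylsilyloxy)phenyl]prop-2-enoyl chloride
Conditions: (COCl)2, DMF (cat.), CH2Cl2, 0 °C → rt; concentrate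
Reagents that add atoms: oxalyl chloride, ClC(=O)C(=O)Cl
Why: The silyl ester reacts with the Vilsmeier chloroiminium salt formed from oxalyl chloride and DMF to give the acid chloride under neutral conditions (acyl chloride formation from a silyl ester), so the aryl silyl ether and the E alkene are kept.

Step 8
Reactants: 7 (4S,5S,6R,7S,10R)-eudesmane-4,6-diol; 10 (E)-3-[3-(tert-butyldimethylsilyloxy)phenyl]prop-2-enoyl chloride
Product: 11 (4S,5S,6R,7S,10R)-4-hydroxyeudesman-6-yl (E)-3-[3-(tert-butyldimethylsilyloxy)phenyl]prop-2-enoate
Conditions: Et3N, DMAP, CH2Cl2, 0 → 40 °C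
Reagents that add atoms: none
Why: DMAP-catalysed acylation (nucleophilic catalysis through the N-acylpyridinium ion) esterifies the secondary 6β-OH while the tertiary 4β-OH is too hindered to compete, and the C6–O bond is not broken, so its configuration is kept.

Step 9
Reactants: 11 (4S,5S,6R,7S,10R)-4-hydroxyeudesman-6-yl (E)-3-[3-(tert-butyldimethylsilyloxy)phenyl]prop-2-enoate
Product: 12 (4S,5S,6R,7S,10R)-4-hydroxyeudesman-6-yl (E)-3-(3-hydroxyphenyl)prop-2-enoate (target, CNP0283603.1)
Conditions: TBAF, AcOH, THF, 0 °C
Reagents that add atoms: none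
Why: Fluoride-induced desilylation cleaves the aryl silyl ether through the strong Si–F bond, and the acetic acid buffer keeps the phenoxide from attacking the cinnamate ester.

Compound list
1 | (2E,6E)-farnesol | CC(C)=CCC/C(C)=C/CC/C(C)=C/CO | starting material
2 | (2E,6E)-farnesyl chloride | CC(C)=CCC/C(C)=C/CC/C(C)=C/CCl | intermediate
3 | (2E,6E)-farnesyl diphosphate | CC(C)=CCC/C(C)=C/CC/C(C)=C/COP(=O)(O)OP(=O)(O)O | intermediate
4 | (R)-germacrene A, (1(10)E,4E,7R)-germacra-1(10),4,11-triene, enzyme-bound | C=C(C)[C@@H]1CC/C(C)=C/CC/C(C)=C/C1 | intermediate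
5 | (4S,5R,7R,10R)-eudesm-11-en-4-ol (eudesm-11-en-4β-ol) | C=C(C)[C@@H]1CC[C@@]2(C)CCC[C@](C)(O)[C@@H]2C1 | intermediate
6 | (4S,5R,7R,10R)-eudesman-4-ol (eudesman-4β-ol) | CC(C)[C@@H]1CC[C@@]2(C)CCC[C@](C)(O)[C@@H]2C1 | intermediate
7 | (4S,5S,6R,7S,10R)-eudesmane-4,6-diol (4β,6β-diol) | CC(C)[C@@H]1CC[C@@]2(C)CCC[C@](C)(O)[C@@H]2[C@@H]1O | intermediate
8 | (E)-3-hydroxycinnamic acid | O=C(O)/C=C/c1cccc(O)c1 | starting material
9 | tert-butyldimethylsilyl (E)-3-[3-(tert-butyldimethylsilyloxy)phenyl]prop-2-enoate | CC(C)(C)[Si](C)(C)OC(=O)/C=C/c1cccc(O[Si](C)(C)C(C)(C)C)c1 | intermediate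
10 | (E)-3-[3-(tert-butyldimethylsilyloxy)phenyl]prop-2-enoyl chloride | O=C(Cl)/C=C/c1cccc(O[Si](C)(C)C(C)(C)C)c1 | intermediate
11 | (4S,5S,6R,7S,10R)-4-hydroxyeudesman-6-yl (E)-3-[3-(tert-butyldimethylsilyloxy)phenyl]prop-2-enoate | CC(C)[C@@H]1CC[C@@]2(C)CCC[C@](C)(O)[C@@H]2[C@@H]1OC(=O)/C=C/c1cccc(O[Si](C)(C)C(C)(C)C)c1 | intermediate
12 | (4S,5S,6R,7S,10R)-4-hydroxyeudesman-6-yl (E)-3-(3-hydroxyphenyl)prop-2-enoate | CC(C)[C@@H]1CC[C@@]2(C)CCC[C@](C)(O)[C@@H]2[C@@H]1OC(=O)/C=C/c1cccc(O)c1 | target

Total step count: 9. Longest linear sequence: 7 steps (steps 1–5, 8 and 9); steps 6 and 7 prepare the acyl fragment.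

Steps most likely to fail

Step 3. The cyclase may deliver water to the 4α face of the C4 cation, or quench the cation by proton loss, so that the 4β-alcohol becomes a minor product. Turnover may also be too low for preparative use. The fallback sets out from 3 and returns at 6, using only known reaction types. A cyclase with the ordinary 4α hydration outcome should convert 3 into eudesm-11-en-4α-ol F1. Hydrogenation as in step 4 should give eudesman-4α-ol F2. Dehydration of this equatorial tertiary alcohol with SOCl2 in pyridine at 0 °C should give eudesm-4(15)-ene F3, because only a C15 hydrogen can stand antiperiplanar to the equatorial leaving group. Ozonolysis (O3, CH2Cl2–MeOH, −78 °C, then Me2S) should give 15-nor-eudesman-4-one F4. Addition of MeMgBr with CeCl3 (THF, −78 → 0 °C) should then occur from the equatorial α face, since the axial β trajectory is blocked by the syn-axial C14 methyl, giving the axial 4β-alcohol 6.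

Step 5. Oxygen may be inserted at another C–H bond (the C11 methine or a ring A methylene) or into the equatorial 6α-H, and the hydrophobic substrate may give low conversion. The fallback sets out from 6 and returns at 7 by hydroxyl-directed C–H silylation. Dehydrogenative silylation of the 4β-OH (Et2SiH2, [Ir(cod)OMe]2, THF, rt) should give the diethyl(hydrido)silyl ether F5. Iridium-catalysed γ-C–H silylation ([Ir(cod)OMe]2, 3,4,7,8-tetramethyl-1,10-phenanthroline, norbornene, THF, 100 °C) should close the oxasilolane F6 onto the syn-axial 6β-H. Closure at C6 gives a five-membered ring fused to ring B, whereas closure at C2 would need a strained bridge across ring A, although some C2 product may form and need separation. Tamao–Fleming oxidation (H2O2, KHCO3, KF, THF–MeOH, 50 °C) proceeds with retention and should give 7.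

Step 8. Acyl transfer to the axial 6β-OH may be slow because this hydroxyl is syn-axial to both C14 and the 4β-OH, so hydrolysis or decomposition of 10 could outrun esterification. The fallback sets out from 7 and returns at 11 by building the cinnamate on the alcohol. Esterification with diethylphosphonoacetic acid (DCC, DMAP cat., CH2Cl2, rt), a small acyl donor that reacts through a ketene-like intermediate, should give the phosphonoacetate F7. A Horner–Wadsworth–Emmons reaction with commercial 3-(tert-butyldimethylsilyloxy)benzaldehyde under Masamune–Roush conditions (LiCl, DBU, MeCN, rt) should then give the E-cinnamate 11.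

Further compounds
F1 | step 3 | (4R,5R,7R,10R)-eudesm-11-en-4-ol (eudesm-11-en-4α-ol) | C=C(C)[C@@H]1CC[C@@]2(C)CCC[C@@](C)(O)[C@@H]2C1
F2 | step 3 | (4R,5R,7R,10R)-eudesman-4-ol (eudesman-4α-ol) | CC(C)[C@@H]1CC[C@@]2(C)CCC[C@@](C)(O)[C@@H]2C1
F3 | step 3 | eudesm-4(15)-ene (5α-H, 7β-isopropyl, 10β-methyl) | CC(C)[C@@H]1CC[C@@]2(C)CCCC(=C)[C@@H]2C1
F4 | step 3 | 15-nor-eudesman-4-one (5α-H, 7β-isopropyl, 10β-methyl) | CC(C)[C@@H]1CC[C@@]2(C)CCCC(=O)[C@@H]2C1
F5 | step 5 | eudesman-4β-yl diethyl(hydrido)silyl ether | CC(C)[C@@H]1CC[C@@]2(C)CCC[C@](C)(O[SiH](CC)CC)[C@@H]2C1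
F6 | step 5 | 4β-O,6β-C-bridged diethyl oxasilolane of eudesman-4β-ol | CC(C)[C@@H]1CC[C@@]2(C)CCC[C@]3(C)O[Si](CC)(CC)[C@H]1[C@H]23
F7 | step 8 | (4S,5S,6R,7S,10R)-4-hydroxyeudesman-6-yl 2-(diethoxyphosphoryl)acetate | CC(C)[C@@H]1CC[C@@]2(C)CCC[C@](C)(O)[C@@H]2[C@@H]1OC(=O)CP(=O)(OCC)OCC
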